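**Retrosynthetic overview**
1. Target 21 ⇐ 4‑methoxyphenol 19 by oxidative demethylation to the quinone and reduction. No ring is formed anywhere in the route; the arene is bought.
2. 19 ⇐ C5–C6 bond: nickel‑electrocatalytic decarboxylative alkenylation of acid 17 (C1–C5 plus arene) with the E‑alkenyl iodide 10 (C6–C16).
3. 10 ⇐ homopropargylic alcohol 9 (Zr‑catalysed methylalumination, iodination) ⇐ vinyl epoxide 8 + acetylide ⇐ diol 7 ⇐ (R)‑glyceraldehyde acetonide 1, which supplies C9; C10=C11 comes from dichloro‑olefination and tandem Negishi coupling.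
4. 17 ⇐ 4‑methoxy‑2‑methylphenol 15 + hydroxy ester 14 (ortho‑allylation) ⇐ geranyl acetate 11 (selective ozonolysis keeps the 2E alkene).

Assumption: (R)‑glyceraldehyde acetonide (from D‑mannitol), geranyl acetate, 4‑methoxy‑2‑methylphenol and 5‑bromo‑2‑methylpent‑2‑ene are bought.

**Route**

Step 1
Reactants: 1 (4R)-2,2-dimethyl-1,3-dioxolane-4-carbaldehyde
Product: 2 (4S)-4-(2,2-dichloroethenyl)-2,2-dimethyl-1,3-dioxolane
Conditions: BrCCl3, PPh3, MeCN, 0 °C to rt
Reagents that add atoms: bromotrichloromethane ClC(Cl)(Cl)Br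
Why: Ramirez‑type gem‑dichloro‑olefination (Wittig reaction of Ph3P=CCl2 made in situ) converts the aldehyde under non‑basic conditions, so the bought stereocentre is carried over unchanged.

Step 2
Reactants: 2 (4S)-4-(2,2-dichloroethenyl)-2,2-dimethyl-1,3-dioxolane, 3 5-bromo-2-methylpent-2-ene
Product: 6 (4S)-4-[(1E)-2,6-dimethylhepta-1,5-dien-1-yl]-2,2-dimethyl-1,3-dioxolane, via homoprenylzinc bromide 4 (not isolated), via chloroalkene 5 (not isolated)
Conditions: 3, Zn dust, LiCl, THF, 50 °C; then 2, PdCl2(DPEphos) (5 mol %), 50 °C; then Me2Zn, Pd(PtBu3)2 (5 mol %), THF–NMP, 23 °C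
Reagents that add atoms: dimethylzinc C[Zn]C
Why: Tandem Negishi coupling: the C–Cl bond trans to the dioxolane reacts first (alkylation), then the remaining C–Cl is methylated with retention, which fixes the E trisubstituted alkene without touching the stereocentre.

Step 3
Reactants: 6 (4S)-4-[(1E)-2,6-dimethylhepta-1,5-dien-1-yl]-2,2-dimethyl-1,3-dioxolane
Product: 7 (2S,3E)-4,8-dimethylnona-3,7-diene-1,2-diol
Conditions: AcOH–H2O (4:1), 40 °C
Reagents that add atoms: none
Why: Acid‑catalysed acetal hydrolysis cleaves at the acetal carbon, so the C–O bond of the stereocentre is never broken.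

Step 4
Reactants: 7 (2S,3E)-4,8-dimethylnona-3,7-diene-1,2-diol
Product: 9 (4R,5E)-6,10-dimethylundeca-5,9-dien-1-yn-4-ol, via vinyl epoxide 8 (not isolated)
Conditions: NaH, 1-(2,4,6-triisopropylbenzenesulfonyl)imidazole, THF, 0 °C to rt; then LiC≡CH·H2N(CH2)2NH2, DMSO, rt
Reagents that add atoms: lithium acetylide–ethylenediamine complex [Li+].[C-]#C.NCCN
Why: Primary‑selective sulfonylation and Williamson closure give the terminal epoxide with the carbinol C–O intact, and SN2 opening by acetylide at the unhindered CH2 (no Lewis acid) gives the homopropargylic alcohol with the configuration retained.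

Step 5
Reactants: 9 (4R,5E)-6,10-dimethylundeca-5,9-dien-1-yn-4-ol
Product: 10 (1E,4R,5E)-1-iodo-2,6,10-trimethylundeca-1,5,9-trien-4-ol
Conditions: Me3Al (3 equiv), Cp2ZrCl2 (0.3 equiv), CH2Cl2, 0 °C to rt; then iodine, THF, −30 °C
Reagents that add atoms: trimethylaluminium C[Al](C)C; iodine [I][I]
Why: Negishi zirconium‑catalysed carboalumination adds Me–Al syn across the terminal alkyne (Me to the internal carbon) and iodinolysis proceeds with retention, giving the E alkenyl iodide; the trisubstituted alkenes and the aluminium alkoxide are inert.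

Step 6
Reactants: 11 (2E)-3,7-dimethylocta-2,6-dien-1-yl acetate (geranyl acetate)
Product: 12 (2E)-3-methyl-6-oxohex-2-en-1-yl acetate
Conditions: O3 (1.0 equiv), CH2Cl2–pyridine, −78 °C; then Me2S
Reagents that add atoms: ozone [O-][O+]=O
Why: Chemoselective ozonolysis: the allylic acetate deactivates the 2,3‑alkene, so one equivalent of ozone cleaves only the terminal trisubstituted alkene.

Step 7
Reactants: 12 (2E)-3-methyl-6-oxohex-2-en-1-yl acetate
Product: 14 methyl (4E)-6-hydroxy-4-methylhex-4-enoate, via acetoxy ester 13 (not isolated)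
Conditions: KOH, iodine, MeOH, 0 °C to rt
Reagents that add atoms: methanol CO
Why: Oxidative esterification of the aldehyde through its hemiacetal by hypoiodite, followed in the same pot by base‑catalysed transesterification of the acetate.

Step 8
Reactants: 14 methyl (4E)-6-hydroxy-4-methylhex-4-enoate, 15 4-methoxy-2-methylphenol
Product: 16 methyl (4E)-6-(2-hydroxy-5-methoxy-3-methylphenyl)-4-methylhex-4-enoate
Conditions: activated acidic Al2O3, 15 (2 equiv), 1,2-dichloroethane, 80 °C
Reagents that add atoms: none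
Why: Alumina‑directed ortho‑allylation (surface‑templated Friedel–Crafts reaction): the allyl cation from the primary allylic alcohol attacks the only free position ortho to the bound phenol through its primary terminus, keeping the E alkene.

Step 9
Reactants: 16 methyl (4E)-6-(2-hydroxy-5-methoxy-3-methylphenyl)-4-methylhex-4-enoate
Product: 17 (4E)-6-(2-hydroxy-5-methoxy-3-methylphenyl)-4-methylhex-4-enoic acid
Conditions: LiOH, THF–H2O, rt, argon; then aq. HCl
Reagents that add atoms: lithium hydroxide [Li+].[OH-]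
Why: Ester saponification, run under argon to keep the electron‑rich phenoxide from air oxidation.

Step 10
Reactants: 17 (4E)-6-(2-hydroxy-5-methoxy-3-methylphenyl)-4-methylhex-4-enoic acid, 10 (1E,4R,5E)-1-iodo-2,6,10-trimethylundeca-1,5,9-trien-4-ol
Product: 19 2-[(2E,6E,9R,10E)-9-hydroxy-3,7,11,15-tetramethylhexadeca-2,6,10,14-tetraen-1-yl]-4-methoxy-6-methylphenol, via phthalimide ester 18 (not isolated)
Conditions: 17 (1.5 equiv), N-hydroxyphthalimide, DIC, NMP, rt; then 10, NiCl2·6H2O (20 mol %), 2,2′-bipyridine, AgNO3 (30 mol %), Mg anode, RVC cathode, constant current, rt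
Reagents that add atoms: none
Why: Proposed new method: nickel‑electrocatalytic decarboxylative C(sp3)–C(sp2) fragment coupling run with no protecting group, on an in‑situ redox‑active ester that carries a free 2,6‑dialkyl‑4‑methoxyphenol (itself a radical‑chain inhibitor) and an E trisubstituted alkenyl iodide that carries a free secondary allylic carbinol, a substrate pairing that to my knowledge has not been shown; cathodically formed zerovalent nickel adds oxidatively to the C–I bond of 10 with retention of geometry, one‑electron reduction of 18 releases CO2, phthalimide anion and the primary C5 radical (its only rearrangement, the homoallyl/cyclopropylcarbinyl shift, is degenerate), the alkenylnickel species captures the radical and reductive elimination forms C5–C6, while the net reductive medium leaves the phenol unoxidised, hydrogen‑atom donation from the solvent‑bound phenol is slower than radical capture, and the C9 stereocentre three bonds away is untouched; closest known reaction type: nickel‑catalysed electroreductive decarboxylative alkenylation of N‑hydroxyphthalimide esters with alkenyl halides.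

Step 11
Reactants: 19 2-[(2E,6E,9R,10E)-9-hydroxy-3,7,11,15-tetramethylhexadeca-2,6,10,14-tetraen-1-yl]-4-methoxy-6-methylphenol
Product: 21 2-[(2E,6E,9R,10E)-9-hydroxy-3,7,11,15-tetramethylhexadeca-2,6,10,14-tetraen-1-yl]-6-methylbenzene-1,4-diol, via quinone 20 (not isolated)
Conditions: PhI(OAc)2, MeCN–H2O (2:1), 0 °C; then aq. Na2S2O4
Reagents that add atoms: water O
Why: Oxidative demethylation of the 4‑methoxyphenol (water adds at C4, methanol leaves) gives the benzoquinone, which dithionite reduces to the hydroquinone; the alkenes and the allylic carbinol are untouched under these near‑neutral conditions.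

**Compound list**
1 | (4R)-2,2-dimethyl-1,3-dioxolane-4-carbaldehyde | O=C[C@H]1COC(C)(C)O1 | starting material
2 | (4S)-4-(2,2-dichloroethenyl)-2,2-dimethyl-1,3-dioxolane | ClC(Cl)=C[C@H]1COC(C)(C)O1 | intermediate
3 | 5-bromo-2-methylpent-2-ene | CC(C)=CCCBr | starting material
4 | (4-methylpent-3-en-1-yl)zinc bromide | CC(C)=CCC[Zn]Br | intermediate
5 | (4S)-4-[(1Z)-2-chloro-6-methylhepta-1,5-dien-1-yl]-2,2-dimethyl-1,3-dioxolane | CC(C)=CCC/C(Cl)=C/[C@H]1COC(C)(C)O1 | intermediate
6 | (4S)-4-[(1E)-2,6-dimethylhepta-1,5-dien-1-yl]-2,2-dimethyl-1,3-dioxolane | CC(C)=CCC/C(C)=C/[C@H]1COC(C)(C)O1 | intermediate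
7 | (2S,3E)-4,8-dimethylnona-3,7-diene-1,2-diol | CC(C)=CCC/C(C)=C/[C@H](O)CO | intermediate
8 | (2S)-2-[(1E)-2,6-dimethylhepta-1,5-dien-1-yl]oxirane | CC(C)=CCC/C(C)=C/[C@H]1CO1 | intermediate
9 | (4R,5E)-6,10-dimethylundeca-5,9-dien-1-yn-4-ol | CC(C)=CCC/C(C)=C/[C@H](O)CC#C | intermediate
10 | (1E,4R,5E)-1-iodo-2,6,10-trimethylundeca-1,5,9-trien-4-ol | CC(C)=CCC/C(C)=C/[C@H](O)C/C(C)=C/I | intermediate
11 | (2E)-3,7-dimethylocta-2,6-dien-1-yl acetate (geranyl acetate) | CC(C)=CCC/C(C)=C/COC(C)=O | starting material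
12 | (2E)-3-methyl-6-oxohex-2-en-1-yl acetate | O=CCC/C(C)=C/COC(C)=O | intermediate
13 | methyl (4E)-6-acetoxy-4-methylhex-4-enoate | COC(=O)CC/C(C)=C/COC(C)=O | intermediate
14 | methyl (4E)-6-hydroxy-4-methylhex-4-enoate | COC(=O)CC/C(C)=C/CO | intermediate
15 | 4-methoxy-2-methylphenol | COc1ccc(O)c(C)c1 | starting material
16 | methyl (4E)-6-(2-hydroxy-5-methoxy-3-methylphenyl)-4-methylhex-4-enoate | COC(=O)CC/C(C)=C/Cc1cc(OC)cc(C)c1O | intermediate
17 | (4E)-6-(2-hydroxy-5-methoxy-3-methylphenyl)-4-methylhex-4-enoic acid | OC(=O)CC/C(C)=C/Cc1cc(OC)cc(C)c1O | intermediate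
18 | 1,3-dioxoisoindolin-2-yl (4E)-6-(2-hydroxy-5-methoxy-3-methylphenyl)-4-methylhex-4-enoate | O=C(CC/C(C)=C/Cc1cc(OC)cc(C)c1O)ON1C(=O)c2ccccc2C1=O | intermediate
19 | 2-[(2E,6E,9R,10E)-9-hydroxy-3,7,11,15-tetramethylhexadeca-2,6,10,14-tetraen-1-yl]-4-methoxy-6-methylphenol | CC(C)=CCC/C(C)=C/[C@H](O)C/C(C)=C/CC/C(C)=C/Cc1cc(OC)cc(C)c1O | intermediate
20 | 2-[(2E,6E,9R,10E)-9-hydroxy-3,7,11,15-tetramethylhexadeca-2,6,10,14-tetraen-1-yl]-6-methylcyclohexa-2,5-diene-1,4-dione | CC(C)=CCC/C(C)=C/[C@H](O)C/C(C)=C/CC/C(C)=C/CC1=CC(=O)C=C(C)C1=O | intermediate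
21 | 2-[(2E,6E,9R,10E)-9-hydroxy-3,7,11,15-tetramethylhexadeca-2,6,10,14-tetraen-1-yl]-6-methylbenzene-1,4-diol | CC(C)=CCC/C(C)=C/[C@H](O)C/C(C)=C/CC/C(C)=C/Cc1cc(O)cc(C)c1O | target

**Totals**
Total steps: 11. Longest linear sequence: 7 (steps 1–5, 10, 11).

**Three steps most likely to fail**

Step 10 (the new coupling). The phenol may quench the C5 radical, or the unprotected partners may interfere with the nickel cycle. The fallback sets out from 17 and 10 and comes back at 19. Acid 17 is converted with N‑hydroxypyridine‑2‑thione and DCC into its Barton ester, 2-thioxopyridin-1(2H)-yl (4E)-6-(2-hydroxy-5-methoxy-3-methylphenyl)-4-methylhex-4-enoate F1. Photolysis of this ester with iodoform (Barton decarboxylative iodination) gives the primary iodide 2-[(2E)-5-iodo-3-methylpent-2-en-1-yl]-4-methoxy-6-methylphenol F2. F2 and 10 are then joined by the established thermal nickel‑catalysed reductive cross‑electrophile coupling of an alkyl iodide with an alkenyl iodide (NiI2, 4,4′-di-tert-butyl-2,2′-bipyridine, manganese powder, DMA, rt), giving 19.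

Step 4. The acetylide may attack the allylic carbon of the vinyl epoxide or add in SN2′ fashion. The fallback sets out from 7 and comes back at 9, and never forms an epoxide. Tin‑catalysed primary tosylation (TsCl, Bu2SnO cat., Et3N) gives (2S,3E)-2-hydroxy-4,8-dimethylnona-3,7-dien-1-yl 4-methylbenzenesulfonate F3. Silylation (TBSOTf, 2,6‑lutidine) gives (2S,3E)-2-[(tert-butyldimethylsilyl)oxy]-4,8-dimethylnona-3,7-dien-1-yl 4-methylbenzenesulfonate F4. Direct SN2 displacement with lithium (trimethylsilyl)acetylide in THF–DMPU gives tert-butyl{[(4R,5E)-6,10-dimethyl-1-(trimethylsilyl)undeca-5,9-dien-1-yn-4-yl]oxy}dimethylsilane F5, and TBAF removes both silyl groups to give 9.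

Step 8. The allyl cation on alumina may be trapped by the ester carbonyl (lactonisation) or give low conversion. The fallback sets out from 14 and 15 and comes back at 16. PBr3 (Et2O, −10 °C) converts 14 into methyl (4E)-6-bromo-4-methylhex-4-enoate F6. The sodium salt of 15 (NaH, toluene) is then alkylated on carbon at its free ortho position by F6; this is an SN2 process with no cation, and it gives 16.

**Further compounds**
F1 | step 10 | 2-thioxopyridin-1(2H)-yl (4E)-6-(2-hydroxy-5-methoxy-3-methylphenyl)-4-methylhex-4-enoate | O=C(CC/C(C)=C/Cc1cc(OC)cc(C)c1O)On1ccccc1=S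
F2 | step 10 | 2-[(2E)-5-iodo-3-methylpent-2-en-1-yl]-4-methoxy-6-methylphenol | ICC/C(C)=C/Cc1cc(OC)cc(C)c1O
F3 | step 4 | (2S,3E)-2-hydroxy-4,8-dimethylnona-3,7-dien-1-yl 4-methylbenzenesulfonate | CC(C)=CCC/C(C)=C/[C@H](O)COS(=O)(=O)c1ccc(C)cc1
F4 | step 4 | (2S,3E)-2-[(tert-butyldimethylsilyl)oxy]-4,8-dimethylnona-3,7-dien-1-yl 4-methylbenzenesulfonate | CC(C)=CCC/C(C)=C/[C@H](O[Si](C)(C)C(C)(C)C)COS(=O)(=O)c1ccc(C)cc1
F5 | step 4 | tert-butyl{[(4R,5E)-6,10-dimethyl-1-(trimethylsilyl)undeca-5,9-dien-1-yn-4-yl]oxy}dimethylsilane | CC(C)=CCC/C(C)=C/[C@H](O[Si](C)(C)C(C)(C)C)CC#C[Si](C)(C)C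
F6 | step 8 | methyl (4E)-6-bromo-4-methylhex-4-enoate | COC(=O)CC/C(C)=C/CBr
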